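The readings are simulated with made-up constants; the scatter is artificial.

Split the ratio of isomer of the product to target into a part present from the first moment and a part that grows with time, then ask which part leads at each asked time.

| flask | starting material | partner | protic impurity | catalyst | added ligand | remark | time |
|---|---|---|---|---|---|---|---|
| larch | 0.41 M | 0.328 M | 8.2 mM | 7 mM | 18 mM | run made earlier |  |
| cedar | 0.41 M | 0.328 M | 8.2 mM | 7 mM | 29 mM | run made earlier |  |
| flask | 0.41 M | 0.328 M | 8.20 mM | 7.0 mM | 13 mM |  | 4.0 min |

| run | time / min | isomer of the product / % | target / % | starting material / % |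
|---|---|---|---|---|
| larch | 0.250 | 0 | 11 | 84 |
| larch | 0.417 | 1 | 21 | 77 |
| larch | 0.667 | 8 | 18 | 70 |
| larch | 0.833 | 6 | 23 | 69 |
| larch | 1.33 | 8 | 25 | 65 |
| larch | 2.00 | 13 | 25 | 63 |
| larch | 3.00 | 16 | 23 | 58 |
| cedar | 0.167 | 2 | 9 | 86 |
| cedar | 0.500 | 3 | 19 | 74 |
| cedar | 0.833 | 6 | 25 | 71 |
| cedar | 1.33 | 9 | 26 | 63 |
| cedar | 2.00 | 14 | 26 | 60 |
| cedar | 2.50 | 15 | 25 | 62 |
| cedar | 3.00 | 15 | 24 | 58 |

(each reading ± 1.5 percentage points)

- ratio of isomer of the product to target at 2.5 s
- ratio of isomer of the product to target at 25 s
- ratio of isomer of the product to target at 4.0 min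



I pictured two extremes. In one, the isomer grows beside the target, so the ratio stands flat at a direct share, the selectivity factor of the two routes. In the other, it grows out of the target, so the ratio starts at zero and climbs. The real flask must lie between, and I took the sum.

Pooling larch and cedar, I read 0.250 at 0.833 min and 0.660 at 3.00 min. So the climb was 0.189 min⁻¹, and the line met time zero at 0.0926, not at zero. Their quotient, 0.490 min, is the handover time, when the climbing part equals the flat part.

| Asked time | Flat part | Climbing part | Sum |
|---|---|---|---|
| 2.5 s | 0.0926 | 0.00788 | 0.100 |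
| 25 s | 0.0926 | 0.0788 | 0.171 |
| 4.0 min | 0.0926 | 0.756 | 0.849 |

I held the last sum loosely: it lies later than the latest reading, and this flask carries less added ligand than larch or cedar.

The forecast gave 0.02, 0.07 and 1.1, holding that “it looks mainly sequential”.

The flask gave 0.108, 0.182 and 1.15.

    starting material + partner ⇌ target (K = 2.50 M⁻¹, k = 0.0380 M⁻¹ s⁻¹)
    starting material + partner ⇌ isomer of the product (K = 320 M⁻¹, k = 0.00380 M⁻¹ s⁻¹)
    target + catalyst ⇌ isomer of the product + catalyst, rate k3*[catalyst]*[target] forward; the back reaction follows from the equilibrium constant (k = 0.580 M⁻¹ s⁻¹)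
    catalyst + added ligand ⇌ idle complex (K = 180 M⁻¹, k = 0.580 M⁻¹ s⁻¹)
    starting material + protic impurity → quenched substrate (k = 0.310 M⁻¹ s⁻¹)

At the start, the forward rate to target stood at ten times the forward rate to isomer. At 25 s, before my handover, the flask's ratio exceeded the flat part by 0.0894, still less than that part.

In the neighbour with 0.0042 M of catalyst, I kept the flat part and scaled the climb with the charge, which moved the handover to 0.816 min and gave 0.140 at 25 s. That neighbour flask gave 0.158.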